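Your vessel is closed, stirred and held at constant temperature, and both solids start undissolved.

| flask | solid substrate | solid reagent | remark | time |
|---|---|---|---|---|
| teal | 0.020 M | 1.1 equiv | the very flask that is asked about, followed so far |  |
| grey | 0.020 M | 0.74 equiv | run made earlier |  |
| flask | 0.020 M | 1.10 equiv |  | 2.5 d |

| run | time / h | target / % | solid product / % |
|---|---|---|---|
| teal | 1.33 | 0 | 0 |
| teal | 3.00 | 6 | 0 |
| teal | 4.00 | 11 | 1 |
| teal | 6.00 | 15 | 1 |
| teal | 8.00 | 15 | 2 |
| grey | 4.00 | 12 | 0 |
| grey | 10.0 | 16 | 2 |
| grey | 20.0 | 13 | 0 |
| grey | 30.0 | 16 | 0 |
| grey | 40.0 | 18 | 2 |

(readings scatter by 1.5 percentage points)

- what is said of target includes solid product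
- solid substrate, solid product, solid reagent is a solid; its amount is given per volume of the solution
- at the start none of the solid reagent is in solution
- at the start none of the solid substrate is in solution

- north-east: doubling the dissolution coefficient of the solid reagent, all else as stated
- south-east: doubling the solubility of the solid substrate, all else as stated
- west: doubling the dissolution coefficient of the solid substrate, all else as stated
- south-west: doubling the solubility of the solid reagent, all else as stated

- target and solid product together at 2.5 d, in percent of the solid substrate charged
- the change that raises the amount of target and solid product together at 2.5 d, in percent of the solid substrate charged most ("none" if none brings more than 2 percentage points) (north-east / south-east / west / south-west / none)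
- amount of target and solid product together at 2.5 d, in percent of the solid substrate charged, after south-east

The teal flask is charged with 1.1 equiv of solid reagent, so the solid substrate is the limiting reagent by charge, and you write the balance of the solid substrate. At 8.00 h the teal flask reads 15 % of target and 2 % of solid product, which leaves 83.0 % of the charge. Call this the unclaimed share: the part of the solid substrate charged that stands in neither target nor solid product.

But the grey flask, with 0.74 equiv of solid reagent, still reads 18 % of target at 40.0 h, so this run, which differs from the teal flask in both reagent and time, shows no fall in target against a scatter of 1.5 percentage points. I therefore keep the unclaimed share for the teal flask at 2.5 d and expect 17.0 %. The readings cannot say whether that share still lies as solid or has left by another path.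

The forecast gives 17 %, chooses south-east, and expects 30 % after that change, on this ground: “The likeliest explanation is a reversible solution reaction, with both saturated solids fixing the activities.”

The teal flask gives 17.2 %. The best change is south-west, worth 10 points, while south-east gives 12.3 %.

    solid reagent ⇌ partner, rate k1*(cs1 - [partner]) while solid is left; crystals form when [partner] > cs1 (solubility = 6.70 mM, k = 0.270 h⁻¹)
    dissolved substrate + partner → target (k = 64.0 L mol⁻¹ h⁻¹)
    solid product ⇌ target, rate k3*(cs3 - [target]) while solid is left; crystals form when [target] > cs3 (solubility = 9.40 mM, k = 1.60 h⁻¹)
    2 dissolved substrate → side product A (k = 100 L mol⁻¹ h⁻¹)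
    solid substrate ⇌ dissolved substrate, rate k5*(cs5 - [dissolved substrate]) while solid is left; crystals form when [dissolved substrate] > cs5 (solubility = 15.0 mM, k = 0.620 h⁻¹)
    solid substrate + target → side product B (k = 0.700 L mol⁻¹ h⁻¹)

The unclaimed share, read as 83.0 % in the teal flask at 8.00 h, is not solid still waiting: at 2.50 d the teal flask holds 0 % of solid substrate and 82.7 % of side product A, each side product A counted as the two dissolved substrate it holds. The path from two dissolved substrate to side product A is the main reason: the run without it reaches 99.5 % of target and solid product, against 17.2 %. The neighbour charged with 0.0050 M of solid substrate gives 29.3 %, so its unclaimed share is 70.7 %, and it holds 70.7 % of side product A.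

The earlier runs and the new flask come from a simulation for substances that don't exist; noise was put on by code.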